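**Retrosynthetic overview**
- The target is reached by desilylation of its 13-O-silyl ether; the 6β-acetate comes from a 1,2-acyloxy shift in the α-epoxide of the C6=C7 dienol acetate of a 7-oxo-Δ8 enone, and the ketone from allylic oxidation of a (13R)-13-silyloxylabda-8,14-diene.
- Both rings are made in one proton-initiated, reagent-controlled bicyclisation of the acyclic (R)-geranyllinalyl silyl ether: ring A closes first (C4–C5 bond), ring B second (C9–C10 bond), and the C8 cation loses 9α-H to give the Δ8 alkene.
- The acyclic precursor comes from (2E,6E,10E)-geranylgeraniol by Sharpless epoxidation and reductive 1,3-transposition, so C13 is fixed before any ring exists.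

Assumption: (2E,6E,10E)-geranylgeraniol (annatto-derived bulk grade) is taken as a cheap commercial starting material; labdane numbering and α/β face descriptors are used for all bicyclic compounds.

**Step 1**
Reactants: 1 (2E,6E,10E)-geranylgeraniol
Product: 2 (2R,3R)-2,3-epoxygeranylgeraniol
Conditions: Ti(OiPr)4 (10 mol%), diethyl D-(−)-tartrate (12 mol%), t-BuOOH, 4 Å sieves, CH2Cl2, −20 °C
Reagents that add atoms: tert-butyl hydroperoxide, CC(C)(C)OO
Why: Sharpless asymmetric epoxidation touches only the allylic-alcohol alkene, and the D-(−)-tartrate ligand delivers oxygen to the face that gives the (2R,3R)-epoxide, whose C3 becomes C13 (R) of the target.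

**Step 2**
Reactants: 2 (2R,3R)-2,3-epoxygeranylgeraniol
Product: 3 (2S,3R)-2,3-epoxygeranylgeranyl iodide
Conditions: PPh3, I2, imidazole, Et2O/MeCN, 0 °C
Reagents that add atoms: iodine, II
Why: Garegg–Samuelsson (Appel-type) iodination replaces the primary hydroxyl under neutral conditions without opening the epoxide or touching a stereocentre (the C2 descriptor changes only because iodine outranks oxygen).

**Step 3**
Reactants: 3 (2S,3R)-2,3-epoxygeranylgeranyl iodide
Product: 5 (3R,6E,10E)-geranyllinalyl tert-butyldimethylsilyl ether, via lithium alkoxide 4 (not isolated)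
Conditions: t-BuLi (2.1 equiv), Et2O, −78 °C; then TBSOTf, −78 → 0 °C
Reagents that add atoms: tert-butyldimethylsilyl triflate, CC(C)(C)[Si](C)(C)OS(=O)(=O)C(F)(F)F
Why: Lithium–iodine exchange followed by β-elimination (reductive epoxide opening) gives the tertiary vinyl carbinol as its alkoxide with the C3–O bond intact, so the R configuration is kept, and in-situ O-silylation masks the oxygen.

**Step 4**
Reactants: 5 (3R,6E,10E)-geranyllinalyl tert-butyldimethylsilyl ether
Product: 6 (13R)-13-(tert-butyldimethylsilyloxy)labda-8,14-diene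
Conditions: (R)-2-hydroxy-2'-(2-fluorobenzyloxy)-1,1'-binaphthyl·SnCl4 (2 equiv, ligand recovered), toluene, −78 °C, 2–4 d
Reagents that add atoms: none
Why: Proposed new method: the chiral Lewis-acid-assisted Brønsted acid protonates the terminal trisubstituted alkene (precedent: its enantioselective cyclisations of homofarnesol and of the tertiary vinyl carbinol nerolidol) and triggers chair–chair closure of ring A then ring B with anti addition across both E alkenes, which sets the trans ring fusion (10β-CH3, 5α-H) in the absolute sense known for the (R)-ligand, while the bulky tertiary silyl ether oxygen, which can reach the axial 9α-H through a six-membered arrangement but is too hindered to bond to the tertiary C8 cation, is proposed to act as internal base so that the cation loses 9α-H and gives the Δ8 alkene; the closest known reaction type is the acid-promoted polyene cyclisation terminated by a tethered oxygen function.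

**Step 5**
Reactants: 6 (13R)-13-(tert-butyldimethylsilyloxy)labda-8,14-diene
Product: 7 (13R)-13-(tert-butyldimethylsilyloxy)labda-8,14-dien-7-one
Conditions: CrO3, 3,5-dimethylpyrazole, CH2Cl2, −20 °C
Reagents that add atoms: chromium trioxide, O=[Cr](=O)=O
Why: Allylic oxidation with the hexavalent chromium–dimethylpyrazole complex converts the ring allylic methylene C7 of the tetrasubstituted alkene into the enone carbonyl (C11 is more shielded, the vinyl group has no allylic hydrogen), and no stereocentre is involved.

**Step 6**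
Reactants: 7 (13R)-13-(tert-butyldimethylsilyloxy)labda-8,14-dien-7-one
Product: 9 (13R)-7-acetoxy-13-(tert-butyldimethylsilyloxy)labda-6,8,14-triene, via lithium dienolate 8 (not isolated)
Conditions: LiN(iPr)2 (LDA), THF, −78 °C; then Ac2O, −78 → 0 °C
Reagents that add atoms: acetic anhydride, CC(=O)OC(C)=O
Why: Kinetic α'-deprotonation of the enone at C6 and O-acylation of the lithium enolate give the cross-conjugated dienol acetate, with no stereocentre created.

**Step 7**
Reactants: 9 (13R)-7-acetoxy-13-(tert-butyldimethylsilyloxy)labda-6,8,14-triene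
Product: 11 (13R)-6β-acetoxy-13-(tert-butyldimethylsilyloxy)labda-8,14-dien-7-one, via epoxy acetate 10 (not isolated)
Conditions: dimethyldioxirane, acetone/CH2Cl2, −40 → 0 °C; evaporate; toluene, 100 °C
Reagents that add atoms: dimethyldioxirane, CC1(C)OO1
Why: Dioxirane epoxidation should start at C6 (largest HOMO coefficient of the 2-acetoxydiene, least hindered carbon) on the α face because the C19 and C20 methyls block the β face, and the thermal enol ester epoxide rearrangement (intramolecular 1,2-acyloxy shift with inversion at the migration terminus) then delivers the acetate to C6 from the β face, giving the axial 6β-acetate and the C7 ketone.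

**Step 8**
Reactants: 11 (13R)-6β-acetoxy-13-(tert-butyldimethylsilyloxy)labda-8,14-dien-7-one
Product: 12 (13R)-6β-acetoxy-13-hydroxylabda-8,14-dien-7-one (target, 5S,6S,10S,13R)
Conditions: HF·pyridine, pyridine, THF, 0 °C → rt
Reagents that add atoms: none
Why: Buffered fluoride desilylation frees the tertiary alcohol under conditions too mild to epimerise or cleave the α-keto acetate or to ionise the tertiary allylic alcohol.

**Compound list**
1 | (2E,6E,10E)-geranylgeraniol | OC/C=C(\C)CC/C=C(\C)CC/C=C(\C)CCC=C(C)C | starting material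
2 | (2R,3R)-2,3-epoxygeranylgeraniol | OC[C@H]1O[C@]1(C)CC/C=C(\C)CC/C=C(\C)CCC=C(C)C | intermediate
3 | (2S,3R)-2,3-epoxygeranylgeranyl iodide | IC[C@H]1O[C@]1(C)CC/C=C(\C)CC/C=C(\C)CCC=C(C)C | intermediate
4 | lithium (3R,6E,10E)-geranyllinalyl oxide | C=C[C@](C)([O-])CC/C=C(\C)CC/C=C(\C)CCC=C(C)C.[Li+] | intermediate (not isolated)
5 | (3R,6E,10E)-geranyllinalyl tert-butyldimethylsilyl ether | C=C[C@](C)(O[Si](C)(C)C(C)(C)C)CC/C=C(\C)CC/C=C(\C)CCC=C(C)C | intermediate
6 | (13R)-13-(tert-butyldimethylsilyloxy)labda-8,14-diene (5S,10S) | C=C[C@](C)(O[Si](C)(C)C(C)(C)C)CCC1=C(C)CC[C@H]2C(C)(C)CCC[C@]12C | intermediate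
7 | (13R)-13-(tert-butyldimethylsilyloxy)labda-8,14-dien-7-one | C=C[C@](C)(O[Si](C)(C)C(C)(C)C)CCC1=C(C)C(=O)C[C@H]2C(C)(C)CCC[C@]12C | intermediate
8 | lithium (13R)-13-(tert-butyldimethylsilyloxy)labda-6,8,14-trien-7-olate | C=C[C@](C)(O[Si](C)(C)C(C)(C)C)CCC1=C(C)C([O-])=C[C@H]2C(C)(C)CCC[C@]12C.[Li+] | intermediate (not isolated)
9 | (13R)-7-acetoxy-13-(tert-butyldimethylsilyloxy)labda-6,8,14-triene | C=C[C@](C)(O[Si](C)(C)C(C)(C)C)CCC1=C(C)C(OC(C)=O)=C[C@H]2C(C)(C)CCC[C@]12C | intermediate
10 | (13R)-7β-acetoxy-6α,7α-epoxy-13-(tert-butyldimethylsilyloxy)labda-8,14-diene | C=C[C@](C)(O[Si](C)(C)C(C)(C)C)CCC1=C(C)[C@]3(OC(C)=O)O[C@@H]3[C@H]2C(C)(C)CCC[C@]12C | intermediate (not isolated)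
11 | (13R)-6β-acetoxy-13-(tert-butyldimethylsilyloxy)labda-8,14-dien-7-one | C=C[C@](C)(O[Si](C)(C)C(C)(C)C)CCC1=C(C)C(=O)[C@@H](OC(C)=O)[C@H]2C(C)(C)CCC[C@]12C | intermediate
12 | (13R)-6β-acetoxy-13-hydroxylabda-8,14-dien-7-one | C=C[C@](C)(O)CCC1=C(C)C(=O)[C@@H](OC(C)=O)[C@H]2C(C)(C)CCC[C@]12C | target

**Step count**
Total steps: 8. Longest linear sequence: 8 (fully linear from 1).

**Steps most likely to fail, with fallbacks**

Step 4 (bicyclisation) is the riskiest. The silyl ether may fail to steer proton loss to C9, and imperfect facial control would give the ent-decalin diastereomer, which would have to be removed by chromatography or crystallisation at the enone stage. Fallback, setting out from 5 and returning at 7: the same protonative cyclisation is allowed to end by undirected loss of the axial 7α-H, the usual outcome, giving the Δ7 isomer (13R)-13-(tert-butyldimethylsilyloxy)labda-7,14-diene F1. Sensitised photo-oxygenation (O2, hν, tetraphenylporphyrin, CH2Cl2; Schenck ene reaction) adds singlet oxygen to C7 on the open α face with abstraction of the axial 9α-H and gives (13R)-13-(tert-butyldimethylsilyloxy)-7α-hydroperoxylabda-8,14-diene F2. Ac2O/pyridine (Kornblum–DeLaMare-type dehydration) turns F2 into enone 7, so step 5 is bypassed; any 6 formed alongside F1 still goes through step 5 to the same enone.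

Step 7 (epoxidation and acyloxy shift) can fail in two ways: the dioxirane may attack the tetrasubstituted C8=C9 bond, or the allylic epoxy acetate may ionise and rearrange with retention to the 6α-acetate. Fallback, setting out from 7 and returning at 12: Mn(OAc)3 in refluxing benzene acetoxylates the α'-position from the open α face and gives (13R)-6α-acetoxy-13-(tert-butyldimethylsilyloxy)labda-8,14-dien-7-one F5. Soft enolisation (TBSOTf, Et3N, CH2Cl2) converts it into (13R)-6-acetoxy-7,13-bis(tert-butyldimethylsilyloxy)labda-6,8,14-triene F6. HF·pyridine then removes both silyl groups, and the liberated enol ketonises by kinetic protonation at C6 from the α face, which places the acetate β and gives 12 directly.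

Step 5 (allylic oxidation) may give the C11 ketone or the 7,11-dione. Fallback, setting out from 6 and returning at 7: photo-oxygenation of the tetrasubstituted alkene (O2, hν, tetraphenylporphyrin) with abstraction of the axial 7α-H gives (13R)-13-(tert-butyldimethylsilyloxy)-9α-hydroperoxylabda-7,14-diene F3. PPh3 reduces it to (13R)-13-(tert-butyldimethylsilyloxy)labda-7,14-dien-9α-ol F4. Pyridinium chlorochromate in CH2Cl2 (Babler–Dauben oxidative 1,3-transposition of a tertiary allylic alcohol) then gives enone 7.

**Further compounds**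
F1 | step 4 | (13R)-13-(tert-butyldimethylsilyloxy)labda-7,14-diene | C=C[C@](C)(O[Si](C)(C)C(C)(C)C)CC[C@H]1C(C)=CC[C@H]2C(C)(C)CCC[C@]12C
F2 | step 4 | (13R)-13-(tert-butyldimethylsilyloxy)-7α-hydroperoxylabda-8,14-diene | C=C[C@](C)(O[Si](C)(C)C(C)(C)C)CCC1=C(C)[C@H](OO)C[C@H]2C(C)(C)CCC[C@]12C
F3 | step 5 | (13R)-13-(tert-butyldimethylsilyloxy)-9α-hydroperoxylabda-7,14-diene | C=C[C@](C)(O[Si](C)(C)C(C)(C)C)CC[C@@]1(OO)C(C)=CC[C@H]2C(C)(C)CCC[C@]12C
F4 | step 5 | (13R)-13-(tert-butyldimethylsilyloxy)labda-7,14-dien-9α-ol | C=C[C@](C)(O[Si](C)(C)C(C)(C)C)CC[C@@]1(O)C(C)=CC[C@H]2C(C)(C)CCC[C@]12C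
F5 | step 7 | (13R)-6α-acetoxy-13-(tert-butyldimethylsilyloxy)labda-8,14-dien-7-one | C=C[C@](C)(O[Si](C)(C)C(C)(C)C)CCC1=C(C)C(=O)[C@H](OC(C)=O)[C@H]2C(C)(C)CCC[C@]12C
F6 | step 7 | (13R)-6-acetoxy-7,13-bis(tert-butyldimethylsilyloxy)labda-6,8,14-triene | C=C[C@](C)(O[Si](C)(C)C(C)(C)C)CCC1=C(C)C(O[Si](C)(C)C(C)(C)C)=C(OC(C)=O)[C@H]2C(C)(C)CCC[C@]12C
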